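**Assumptions (one line):** The target SMILES is the trans-2,3-diaryl isomer, (2S,3S) by CIP. I assume the (2S,5S)-thiolane catalyst gives this sense; if screening shows otherwise, use the (2R,5R) enantiomer. MOM is the global phenol protecting group.

## Retrosynthesis
1. Disconnect the stilbene C=C–aryl bond (Suzuki). This gives a C6-Bpin trans-2,3-diaryl-dihydrobenzofuran and (E)-β-iodo-MOM-isorhapontigenin precursor (a vinyl iodide made by Takai olefination). The Bpin comes from sterically controlled Ir C–H borylation.
2. Disconnect the dihydrofuran by a formal [4+1] between an o-quinone methide (o-QM) and a benzylic sulfonium ylide. The o-QM comes from a sulfone of a 2-hydroxybenzhydrol. The ylide comes from a chiral C2-symmetric sulfide and the aryl carbene of MOM-vanillin tosylhydrazone.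
3. The [4+1] forms the only new ring (C2–C3 and C2–O) and sets both stereocentres (trans). The benzhydrol is built from 2,6-dihydroxybenzaldehyde and the 3,5-bis(MOMO)phenyl anion. Ring order: dihydrofuran first, then the C6-aryl–vinyl bond, then global deprotection.

## Route

**Step 1**
Reactants: 1 (2,6-dihydroxybenzaldehyde)
Product: 2 (2-hydroxy-6-(methoxymethoxy)benzaldehyde)
Conditions: MOMCl (1.0 equiv), i-Pr2NEt, CH2Cl2, 0 °C
Reagents that add atoms: MOMCl, COCCl
Why: Mono-O-MOM protection of one of two equivalent chelated phenols (no regiochemistry issue). One ortho OH stays free for the later o-QM.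

**Step 2**
Reactants: 3 (5-bromoresorcinol)
Product: 4 (1-bromo-3,5-bis(methoxymethoxy)benzene)
Conditions: NaH (2.3 equiv), MOMCl (2.2 equiv), THF/DMF, 0 °C to rt
Reagents that add atoms: MOMCl, COCCl
Why: Standard bis-MOM protection of both phenols.

**Step 3**
Reactants: 2 (2-hydroxy-6-(MOMO)benzaldehyde), 4 (aryl bromide)
Product: 5 ([3,5-bis(MOMO)phenyl][2-hydroxy-6-(MOMO)phenyl]methanol, racemic carbinol)
Conditions: 2 + NaH (1.1 equiv), THF, 0 °C; then ArLi [from 4 + n-BuLi, THF, −78 °C] (2.0 equiv), −78 °C to rt; NH4Cl quench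
Reagents that add atoms: none
Why: Br/Li exchange gives the aryllithium, which adds 1,2 to the aldehyde of the sodium phenoxide (organolithium addition). The carbinol stereocentre is irrelevant because it is destroyed in the o-QM.

**Step 4**
Reactants: 5
Product: 6 (2-[(3,5-bis(MOMO)phenyl)(p-tolylsulfonyl)methyl]-3-(MOMO)phenol, racemic)
Conditions: p-TolSO2H (1.5 equiv), CH2Cl2, Na2SO4, rt, 2 h
Reagents that add atoms: p-toluenesulfinic acid, Cc1ccc(S(=O)O)cc1
Why: The electron-rich benzhydryl cation is trapped by sulfinic acid (SN1, sulfone formation). The bench-stable sulfone is a masked o-QM that base releases by loss of sulfinate.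

**Step 5**
Reactants: 7 (vanillin)
Product: 8 (3-methoxy-4-(methoxymethoxy)benzaldehyde)
Conditions: MOMCl, i-Pr2NEt, CH2Cl2, 0 °C to rt
Reagents that add atoms: MOMCl, COCCl
Why: Phenol MOM protection.

**Step 6**
Reactants: 8
Product: 9 (tosylhydrazone of 8, E)
Conditions: TsNHNH2, MeOH, rt
Reagents that add atoms: p-toluenesulfonylhydrazide, Cc1ccc(S(=O)(=O)NN)cc1
Why: Hydrazone condensation. The tosylhydrazone is the bench-stable precursor of the aryldiazomethane (Bamford–Stevens).

**Step 7**
Reactants: 8
Product: 10 ((E)-4-(2-iodovinyl)-2-methoxy-1-(MOMO)benzene)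
Conditions: CHI3 (2 equiv), CrCl2 (6 equiv), THF, 0 °C to rt
Reagents that add atoms: iodoform, IC(I)I
Why: Takai–Utimoto olefination of the aldehyde gives the E-vinyl iodide (E:Z > 95:5).

**Step 8**
Reactants: 11 ((2R,5R)-hexane-2,5-diol)
Product: 12 ((2R,5R)-hexane-2,5-diyl dimethanesulfonate)
Conditions: MsCl (2.3 equiv), Et3N, CH2Cl2, 0 °C
Reagents that add atoms: methanesulfonyl chloride, CS(=O)(=O)Cl
Why: Sulfonylation of both secondary alcohols with retention at carbon, which makes them leaving groups.

**Step 9**
Reactants: 12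
Product: 13 ((2S,5S)-2,5-dimethylthiolane, C2-symmetric chiral sulfide)
Conditions: Na2S·9H2O (1.2 equiv), DMF, 60 °C; isolate by distillation
Reagents that add atoms: sodium sulfide, [Na+].[Na+].[S-2]
Why: Double SN2 displacement (intermolecular, then 5-exo ring closure) inverts both centres. The (R,R) dimesylate gives the (S,S) thiolane, and the CIP priority order is unchanged, so the descriptor flips.

**Step 10**
Reactants: 6 (sulfone), 9 (tosylhydrazone), 13 (chiral sulfide catalyst)
Product: 14 ((2S,3S)-4-(MOMO)-3-[3,5-bis(MOMO)phenyl]-2-[3-methoxy-4-(MOMO)phenyl]-2,3-dihydrobenzofuran)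
Conditions: 6 (1.0 equiv), 9 (1.5 equiv), Cs2CO3 (3 equiv), Rh2(OAc)4 (1 mol%), 13 (20 mol%), BnEt3NCl (10 mol%), 1,4-dioxane, 40 °C, 36 h
Reagents that add atoms: none
Why: Proposed new method: catalytic asymmetric [4+1] annulation of a 4,6-dioxygenated diaryl o-QM (from sulfone 6 by base-induced loss of sulfinate) with a donor-aryl sulfonium ylide (from 9 by diazo formation, Rh-carbene capture by chiral sulfide 13). The ylide carbon adds to the exocyclic o-QM carbon to form C2–C3. The betaine equilibrates (Curtin–Hammett), and the phenoxide then displaces the sulfide by 5-exo-tet SN2 with inversion at C2. The C2-symmetric sulfide fixes the ylide face, and the anti betaine closes to the trans-2,3-diaryl ring, so both stereocentres are set here. The closest known chemistry is the catalytic sulfur-ylide epoxidation (tosylhydrazone/Rh/chiral sulfide) combined with racemic sulfur-ylide/o-QM [4+1] dihydrofuran synthesis. The novelty is the asymmetric version on an electron-rich diaryl o-QM with a semistabilised donor-aryl ylide.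

**Step 11**
Reactants: 14
Product: 15 (C6-pinacolboronate of 14)
Conditions: B2pin2 (0.6 equiv), [Ir(cod)OMe]2 (1.5 mol%), dtbpy (3 mol%), THF, 80 °C, 12 h
Reagents that add atoms: bis(pinacolato)diboron, CC1(C)OB(OC1(C)C)B2OC(C)(C)C(C)(C)O2
Why: Ir-catalysed C–H borylation is sterically controlled. C6 is the only arene C–H with H on both neighbours; every other C–H is ortho to an OMOM or aryl substituent. The sp3 stereocentres are untouched.

**Step 12**
Reactants: 15, 10
Product: 16 (tetra-MOM-protected target, E-stilbene)
Conditions: Pd(PPh3)4 (5 mol%), K3PO4 (3 equiv), THF/H2O (5:1), 60 °C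
Reagents that add atoms: none
Why: Suzuki–Miyaura coupling of the aryl-Bpin with the vinyl iodide is stereoretentive, so E is preserved. The stilbene is installed after the Rh-carbene step so that the alkene is not cyclopropanated.

**Step 13**
Reactants: 16
Product: 17 (Bisisorhapontigenin B)
Conditions: 2 M HCl (aq)/THF/MeOH (1:4:4), 40 °C, dark, 6–8 h
Reagents that add atoms: none
Why: Acid hydrolysis of the four aryl MOM acetals. The aryl methyl ether, trans-dihydrofuran and E-alkene survive these mild conditions, and exclusion of light avoids E/Z isomerisation.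

## Compound list
1 | 2,6-dihydroxybenzaldehyde | O=Cc1c(O)cccc1O | starting material
2 | 2-hydroxy-6-(methoxymethoxy)benzaldehyde | COCOc1cccc(O)c1C=O | intermediate
3 | 5-bromobenzene-1,3-diol (5-bromoresorcinol) | Oc1cc(O)cc(Br)c1 | starting material
4 | 1-bromo-3,5-bis(methoxymethoxy)benzene | COCOc1cc(Br)cc(OCOC)c1 | intermediate
5 | [3,5-bis(MOMO)phenyl][2-hydroxy-6-(MOMO)phenyl]methanol (racemic) | COCOc1cc(OCOC)cc(C(O)c2c(O)cccc2OCOC)c1 | intermediate
6 | 2-[(3,5-bis(MOMO)phenyl)(tosyl)methyl]-3-(MOMO)phenol (racemic) | COCOc1cc(OCOC)cc(C(c2c(O)cccc2OCOC)S(=O)(=O)c2ccc(C)cc2)c1 | intermediate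
7 | vanillin | COc1cc(C=O)ccc1O | starting material
8 | 3-methoxy-4-(methoxymethoxy)benzaldehyde | COCOc1ccc(C=O)cc1OC | intermediate
9 | tosylhydrazone of 8 (E) | COCOc1ccc(/C=N/NS(=O)(=O)c2ccc(C)cc2)cc1OC | intermediate
10 | (E)-4-(2-iodovinyl)-2-methoxy-1-(methoxymethoxy)benzene | COCOc1ccc(/C=C/I)cc1OC | intermediate
11 | (2R,5R)-hexane-2,5-diol | C[C@@H](O)CC[C@@H](C)O | starting material
12 | (2R,5R)-hexane-2,5-diyl dimethanesulfonate | C[C@@H](OS(C)(=O)=O)CC[C@@H](C)OS(C)(=O)=O | intermediate
13 | (2S,5S)-2,5-dimethylthiolane (chiral sulfide catalyst) | C[C@H]1CC[C@H](C)S1 | intermediate (catalyst; prepared in Steps 8–9)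
14 | (2S,3S)-tetra-MOM 6-H dihydrobenzofuran | c1cc(OCOC)c2c(c1)O[C@H](c3ccc(OCOC)c(OC)c3)[C@H]2c4cc(OCOC)cc(OCOC)c4 | intermediate
15 | C6-Bpin derivative of 14 | B5(OC(C)(C)C(C)(C)O5)c1cc(OCOC)c2c(c1)O[C@H](c3ccc(OCOC)c(OC)c3)[C@H]2c4cc(OCOC)cc(OCOC)c4 | intermediate
16 | tetra-MOM-protected target | COc1cc(/C=C/c2cc(OCOC)c3c(c2)O[C@H](c2ccc(OCOC)c(OC)c2)[C@H]3c2cc(OCOC)cc(OCOC)c2)ccc1OCOC | intermediate
17 | Bisisorhapontigenin B | COc1cc(/C=C/c2cc(O)c3c(c2)O[C@H](c2ccc(O)c(OC)c2)[C@H]3c2cc(O)cc(O)c2)ccc1O | target

## Totals
- **Step count:** 13 steps, of which Steps 8–9 prepare the catalyst in a parallel branch.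
- **Longest linear sequence:** 7 steps (1 → 2 → 5 → 6 → 14 → 15 → 16 → 17, i.e. Steps 1, 3, 4, 10, 11, 12, 13).

## Three steps most likely to fail
1. **Step 10 (proposed new asymmetric [4+1]).** Possible problems are low ee or dr, O–H insertion of the Rh-carbene into the phenol, and poor ylide addition to the donor-rich o-QM.
   - Fallback (known chemistry): run the racemic sulfur-ylide/o-QM [4+1] with an achiral sulfide. Use a preformed benzylsulfonium salt of tetrahydrothiophene made from the benzyl bromide of 8 (NaBH4, then CBr4/PPh3), with Cs2CO3 and sulfone 6. This gives trans-14 as a racemate, which is resolved by preparative chiral-phase HPLC, preferably at the stage of 16.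
2. **Step 11 (Ir C–H borylation).** Regioselectivity could leak to the guaiacyl ring, or conversion could be low on this crowded substrate.
   - Fallback: pre-install the C6 handle as an oxygen substituent.
     - Make 4-O-benzyl-2,4,6-trihydroxybenzaldehyde from phloroglucinaldehyde (BnBr, NaHCO3, MeCN; the most acidic 4-OH reacts), then mono-MOM one 2-OH.
     - Run Steps 3, 4 and 10 on this aldehyde to give the C6-OBn analogue of 14.
     - Remove the benzyl group (H2, Pd/C; no alkene is present yet), triflate the C6 phenol (PhNTf2, Et3N), and convert the triflate to the Bpin by Miyaura borylation (B2pin2, PdCl2(dppf), KOAc). This gives 15; continue with Steps 12 and 13.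
3. **Step 13 (global MOM removal).** Acid could ring-open the 2-(4-hydroxyaryl) dihydrofuran through a p-QM and epimerise C2.
   - Fallback: re-run the route with benzyl ethers in place of MOM (same phenols, BnBr). Remove them at the end with BCl3/pentamethylbenzene at −78 °C. This is non-protic, and hydrogenolysis is avoided so the stilbene survives.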